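**Retrosynthetic overview**
1. Feature: ring A is a cyclohexa-1,3-diene (C14=C15–C16=C17) whose two sp3 carbons C8 and C9 carry cis hydrogens and which shares the C9–C14 bond with ring B (C9–C14). This is the imprint of a 2-pyrone that has added across a cis alkene and lost CO2.
2. Key disconnection: C9–C14 and C8–C17, back to a 3,4,6-trisubstituted 2-pyrone (C14–C17) tethered through C13–C12 to C11 of a trans-5-methyl-5,6-dihydropyran-2-one whose carbonyl is C7.
3. Before: C3 arm and 6-bromomethyl group on 4,6-dimethyl-2-pyrone; C12 by oxazolidinone enolate alkylation; C10/C11 by anti-crotylboration; lactone ring by acryloylation and ring-closing metathesis.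
4. After: lactone carbonyl C7 becomes the C6=C7 alkene by lactol Wittig; two more Wittig homologations and a Sharpless epoxidation (C4–C5 oxirane) build C1–C6; the C11 and C19 carbinols are oxidised last.
5. Ring order: dihydropyranone (step 11), then ring B and ring A together (step 12), then the oxirane (step 20).

Key step: step 12

Remark: atoms are numbered C1 (carboxyl carbon) to C20 (acetonyl methyl), ring A = C8, C9, C14–C17, ring B = C9–C14; C19 is carried as the (S)-silyl ether, an arbitrary but defined choice because it ends as a ketone (TBS = tert-butyldimethylsilyl, TES = triethylsilyl, Ipc = isopinocampheyl).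

**Route**

Step 1
Reactants: 1 4,6-dimethyl-2H-pyran-2-one
Product: 2 3-bromo-4,6-dimethyl-2H-pyran-2-one
Conditions: Br2, CH2Cl2, 0 °C → rt; then Et3N
Reagents that add atoms: bromine, BrBr
Why: Electrophilic bromination of the 2-pyrone (halogenation by addition–elimination) should occur at C3, where attack gives a tertiary cation at C4 that is conjugated with the ring oxygen through C5=C6, and Et3N completes the loss of HBr.

Step 2
Reactants: 2 3-bromo-4,6-dimethyl-2H-pyran-2-one
Product: 3 4,6-dimethyl-3-(2-oxopropyl)-2H-pyran-2-one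
Conditions: isopropenyl acetate, Bu3SnOMe, PdCl2[P(o-tol)3]2 (3 mol%), toluene, 100 °C
Reagents that add atoms: isopropenyl acetate, CC(=C)OC(C)=O (delivered as tributyl(2-oxopropyl)stannane formed in the flask with Bu3SnOMe)
Why: Kosugi–Migita acetonylation: the tributyltin enolate of acetone formed in the flask transfers its acetonyl group to the C3–Br bond in a Stille-type palladium-catalysed coupling, which places C18–C20 on pyrone C3 without a base.

Step 3
Reactants: 3 4,6-dimethyl-3-(2-oxopropyl)-2H-pyran-2-one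
Product: 4 3-[(2S)-2-hydroxypropyl]-4,6-dimethyl-2H-pyran-2-one
Conditions: alcohol dehydrogenase ADH-A (Rhodococcus ruber), NAD+ (cat.), i-PrOH, phosphate buffer pH 7.5, 30 °C
Reagents that add atoms: none
Why: Enzymatic carbonyl reduction with Prelog selectivity (hydride from NADH to the Re face of the methyl ketone, 2-propanol as terminal reductant) should give the (S)-carbinol, so that C19 is carried as one defined stereoisomer.

Step 4
Reactants: 4 3-[(2S)-2-hydroxypropyl]-4,6-dimethyl-2H-pyran-2-one
Product: 5 3-[(2S)-2-(TBSO)propyl]-4,6-dimethyl-2H-pyran-2-one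
Conditions: t-BuMe2SiCl, imidazole, DMF, rt
Reagents that add atoms: tert-butyldimethylsilyl chloride, CC(C)(C)[Si](C)(C)Cl
Why: Standard silylation of a secondary alcohol protects the future C19 ketone as a robust silyl ether for the enolate, hydride and oxidation steps that follow.

Step 5
Reactants: 5 3-[(2S)-2-(TBSO)propyl]-4,6-dimethyl-2H-pyran-2-one
Product: 8 6-(bromomethyl)-3-[(2S)-2-(TBSO)propyl]-4-methyl-2H-pyran-2-one, via lithium trienolate 6 (not isolated), via trimethylsilyl ketene acetal 7 (not isolated)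
Conditions: LiN(SiMe3)2, THF, −78 °C; Me3SiCl; then NBS, −78 → 0 °C
Reagents that add atoms: N-bromosuccinimide, O=C1CCC(=O)N1Br
Why: Vinylogous deprotonation of a 6-methyl-2-pyrone: the 6-methyl group gives the linearly conjugated trienolate 6 (the 4-methyl is held anti to the carbonyl by the ring and would give only a cross-conjugated anion), O-silylation gives ketene acetal 7, and NBS attacks its exocyclic methylene terminus because only that restores the 2-pyrone (vinylogous α-bromination of a silyl ketene acetal).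

Step 6
Reactants: 8 6-(bromomethyl)-3-[(2S)-2-(TBSO)propyl]-4-methyl-2H-pyran-2-one; 9 (4R)-4-benzyl-3-propanoyl-1,3-oxazolidin-2-one
Product: 11 (4R)-4-benzyl-3-[(2S)-2-methyl-3-{4-methyl-6-oxo-5-[(2S)-2-(TBSO)propyl]-6H-pyran-2-yl}propanoyl]-1,3-oxazolidin-2-one, via sodium Z-enolate 10 (not isolated)
Conditions: 9, NaN(SiMe3)2, THF, −78 °C; then 8, −78 → −30 °C
Reagents that add atoms: none
Why: Evans asymmetric alkylation: the chelated sodium Z-enolate 10 is alkylated by the allylic-type bromide on the face opposite the benzyl group of the (R)-auxiliary, which sets C12 as S.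

Step 7
Reactants: 11 alkylated imide
Product: 12 6-[(2S)-3-hydroxy-2-methylpropyl]-4-methyl-3-[(2S)-2-(TBSO)propyl]-2H-pyran-2-one
Conditions: NaBH4, THF/H2O, 0 °C → rt
Reagents that add atoms: none
Why: Reductive cleavage of the N-acyl oxazolidinone with borohydride in aqueous THF: the exocyclic imide carbonyl is far more electrophilic than the vinylogous lactone of the pyrone, so the primary alcohol and the recoverable auxiliary should form without touching C12.

Step 8
Reactants: 12 primary alcohol
Product: 13 (2S)-2-methyl-3-{4-methyl-6-oxo-5-[(2S)-2-(TBSO)propyl]-6H-pyran-2-yl}propanal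
Conditions: Dess–Martin periodinane, NaHCO3, CH2Cl2, 0 °C → rt
Reagents that add atoms: none
Why: Dess–Martin oxidation under buffered, non-basic conditions gives the α-stereogenic aldehyde without epimerisation of C12; it is used at once.

Step 9
Reactants: 13 aldehyde
Product: 15 6-[(2S,3S,4R)-3-hydroxy-2,4-dimethylhex-5-en-1-yl]-4-methyl-3-[(2S)-2-(TBSO)propyl]-2H-pyran-2-one, via diisopinocampheylborinate ester 14 (not isolated)
Conditions: (E)-but-2-ene, KOt-Bu, n-BuLi, THF, −78 → −45 °C; (+)-Ipc2BOMe, −78 °C; BF3·OEt2; 13, −78 °C; then NaBO3·4H2O, THF/H2O, rt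
Reagents that add atoms: (E)-but-2-ene, C/C=C/C (delivered as (E)-crotyl-B(Ipc)2 formed in the flask, C/C=C/CB([C@H]1C[C@H]2C[C@@H]([C@@H]1C)C2(C)C)[C@H]1C[C@H]2C[C@@H]([C@@H]1C)C2(C)C)
Why: Brown crotylboration through a closed chair transition state: the E-crotyl geometry gives the 10,11-anti relationship and the isopinocampheyl groups derived from (−)-α-pinene direct the reagent to the Re face of the aldehyde (11S,10R), reagent control that has to override the modest Felkin preference of the C12 centre; perborate is used for the work-up because the pyrone would not tolerate alkaline peroxide.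

Step 10
Reactants: 15 homoallylic alcohol
Product: 16 (2S,3S,4R)-2,4-dimethyl-1-{4-methyl-6-oxo-5-[(2S)-2-(TBSO)propyl]-6H-pyran-2-yl}hex-5-en-3-yl prop-2-enoate
Conditions: acryloyl chloride, Et3N, DMAP (cat.), CH2Cl2, 0 °C
Reagents that add atoms: acryloyl chloride, C=CC(Cl)=O
Why: Acylation of the hindered secondary alcohol with the acid chloride under DMAP catalysis installs C7 and C8 as the acrylate.

Step 11
Reactants: 16 acrylate
Product: 17 (5R,6S)-5-methyl-6-[(2S)-1-{4-methyl-6-oxo-5-[(2S)-2-(TBSO)propyl]-6H-pyran-2-yl}propan-2-yl]-5,6-dihydro-2H-pyran-2-one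
Conditions: second-generation Grubbs catalyst RuCl2(=CHPh)(H2IMes)(PCy3) (5 mol%), CH2Cl2 (0.005 M), 40 °C
Reagents that add atoms: none
Why: Ring-closing metathesis of the acrylate with the terminal vinyl group closes the six-membered α,β-unsaturated lactone with loss of ethylene, which fixes the C8=C9 alkene as cis and keeps the C10 methyl trans to the C11 substituent; the fully substituted pyrone double bonds do not take part.

Step 12
Reactants: 17 pyrone-tethered dihydropyranone
Product: 19 tricyclic lactone (8S,9R,10R,11S,12S,19S) holding rings A and B in which the C7 carbonyl on C8 is bridged to the C11 oxygen, via bridged oxabicyclooctenone adduct 18 (not isolated)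
Conditions: toluene (0.005 M), BHT, degassed, sealed tube, 150–170 °C
Reagents that add atoms: none
Why: Heating should bring the pyrone diene (C14=C15–C16=C17) over the C8=C9 bond of the tethered unsaturated lactone in a concerted, suprafacial [4+2] cycloaddition that forms C9–C14 and C8–C17 and gives the 2-oxabicyclo[2.2.2]octenone 18, which then expels CO2 by retro-[4+2] to leave the cyclohexa-1,3-diene of ring A. The closest known reaction type is the intramolecular Diels–Alder reaction of 2-pyrones with tethered alkenes followed by thermal CO2 extrusion. Ring B closes as a six-membered carbocycle through the four-atom tether C10–C11–C12–C13 (type 1 intramolecular mode, C9–C14 bond), and ring A is the six-membered ring of the cycloaddition itself, completed by the C8–C17 bond. C9 is set by C11, because the C12–C13 arm can deliver C14 only to the lactone face that it occupies (cis to C11–C12, trans to the C10 methyl), and C8 follows from the cis ring alkene, whose suprafacial addition leaves H8 and H9 cis. The step needs dienophile π-face selectivity and the tethered regiochemistry, both enforced by the short tether on C11 (the other face cannot be bridged and the reversed orientation would need a seven-membered bridged ring); endo or exo approach is irrelevant because C14 and C17 end sp2. Dilution, exclusion of oxygen and the lowest workable temperature guard against bimolecular cycloaddition, aromatisation and 1,5-hydrogen shifts of the product diene.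

Step 13
Reactants: 19 tricyclic lactone
Product: 20 tricyclic lactol (C7 hemiacetal, mixture of anomers)
Conditions: i-Bu2AlH, CH2Cl2, −78 °C; aqueous work-up
Reagents that add atoms: none
Why: Partial reduction of a lactone with i-Bu2AlH at −78 °C stops at the aluminium hemiacetal and should give the lactol after work-up; silyl ether and diene are inert.

Step 14
Reactants: 20 tricyclic lactol
Product: 22 ethyl (E)-2-methyl-3-(ring A C8)prop-2-enoate with free C11 hydroxyl and C19 OTBS (8S,9S,10R,11S,12S,19S), via open hydroxy aldehyde 21 (not isolated)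
Conditions: Ph3P=C(CH3)CO2Et, toluene, 80 °C
Reagents that add atoms: ethyl 2-(triphenylphosphoranylidene)propanoate, CCOC(=O)C(C)=P(c1ccccc1)(c1ccccc1)c1ccccc1
Why: Wittig olefination of a lactol through its open hydroxy aldehyde 21 with a stabilised α-methyl ylide gives the E-trisubstituted C6=C7 enoate under near-neutral conditions chosen to spare the epimerisable, allylic C8 centre.

Step 15
Reactants: 22 hydroxy enoate
Product: 23 C11 triethylsilyl ether of 22
Conditions: Et3SiOTf, 2,6-lutidine, CH2Cl2, −78 → 0 °C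
Reagents that add atoms: triethylsilyl trifluoromethanesulfonate, CC[Si](CC)(CC)OS(=O)(=O)C(F)(F)F
Why: Silylation of the hindered C11 carbinol with the silyl triflate blocks conjugate re-addition of this hydroxyl to C7 and masks the future C11 ketone.

Step 16
Reactants: 23 silylated enoate
Product: 24 allylic alcohol (C5 CH2OH, C6=C7 E)
Conditions: i-Bu2AlH, CH2Cl2, −78 °C; aqueous work-up
Reagents that add atoms: none
Why: i-Bu2AlH reduces the conjugated ester to the allylic alcohol by 1,2-addition without touching the alkenes or silyl ethers.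

Step 17
Reactants: 24 allylic alcohol
Product: 25 (E)-enal (C5 aldehyde)
Conditions: MnO2, CH2Cl2, rt
Reagents that add atoms: none
Why: MnO2 oxidises only the allylic alcohol and gives the E-enal with C5 as the aldehyde carbon.

Step 18
Reactants: 25 enal
Product: 26 ethyl (2E,4E)-2,4-dimethylpenta-2,4-dienoate on C8 (C3 ester)
Conditions: Ph3P=C(CH3)CO2Et, toluene, 80 °C
Reagents that add atoms: ethyl 2-(triphenylphosphoranylidene)propanoate, CCOC(=O)C(C)=P(c1ccccc1)(c1ccccc1)c1ccccc1
Why: A second Wittig reaction with the stabilised α-methyl ylide adds C3, C4 and the C4 methyl and gives the E geometry at C4=C5 (ester trans to C6).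

Step 19
Reactants: 26 dienoate
Product: 27 (2E,4E)-dienol (C3 CH2OH)
Conditions: i-Bu2AlH, CH2Cl2, −78 °C; aqueous work-up
Reagents that add atoms: none
Why: 1,2-Reduction of the dienoate with i-Bu2AlH gives the dienol needed for hydroxyl-directed epoxidation.

Step 20
Reactants: 27 dienol
Product: 28 (4S,5S)-4,5-epoxy alcohol (C3 CH2OH, C6=C7 retained)
Conditions: Ti(OiPr)4 (10 mol%), L-(+)-diisopropyl tartrate (12 mol%), t-BuOOH, 4 Å molecular sieves, CH2Cl2, −20 °C
Reagents that add atoms: tert-butyl hydroperoxide, CC(C)(C)OO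
Why: Katsuki–Sharpless asymmetric epoxidation: the titanium-bound allylic alkoxide delivers oxygen only to the adjacent C4=C5 bond, and L-(+)-tartrate, which converts E-2-methyl allylic alcohols into (2S,3S)-epoxy alcohols, sets C4 and C5 as S,S; the C6=C7 and ring alkenes are not allylic alcohols and stay untouched.

Step 21
Reactants: 28 epoxy alcohol
Product: 29 (4R,5S)-epoxy aldehyde (C3 aldehyde; same spatial arrangement as 28)
Conditions: Dess–Martin periodinane, NaHCO3, CH2Cl2, 0 °C
Reagents that add atoms: none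
Why: Buffered Dess–Martin oxidation gives the epoxy aldehyde, which has no α-hydrogen at C4 and therefore cannot epimerise or eliminate.

Step 22
Reactants: 29 epoxy aldehyde
Product: 30 methyl (2E)-enoate of the full C1–C20 skeleton (C11 OTES, C19 OTBS)
Conditions: Ph3P=CHCO2Me, CH2Cl2, rt
Reagents that add atoms: methyl 2-(triphenylphosphoranylidene)acetate, COC(=O)C=P(c1ccccc1)(c1ccccc1)c1ccccc1
Why: Wittig olefination with the stabilised ester ylide gives the E C2=C3 enoate at room temperature without opening the vinyl oxirane.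

Step 23
Reactants: 30 methyl ester
Product: 31 bis-silylated C1 carboxylic acid
Conditions: LiOH, THF/MeOH/H2O, 0 °C → rt; then cold dilute HCl to pH 5
Reagents that add atoms: lithium hydroxide, [Li+].[OH-]
Why: Saponification of the methyl ester with LiOH frees the C1 acid while no ketone is present; C4 carries no hydrogen, so base cannot open the γ,δ-epoxy enoate by elimination, and the silyl ethers should survive.

Step 24
Reactants: 31 bis-silylated acid
Product: 32 C11,C19-diol acid
Conditions: Bu4NF, THF, 0 °C → rt; aq. NH4Cl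
Reagents that add atoms: none
Why: Fluoride-mediated desilylation removes the silyl ethers at C11 and C19 under conditions that leave the acid-labile vinyl oxirane intact.

Step 25
Reactants: 32 diol acid
Product: 33 CNP0214881.1 (target)
Conditions: Dess–Martin periodinane, CH2Cl2, 0 °C → rt
Reagents that add atoms: none
Why: Double Dess–Martin oxidation of the two secondary carbinols gives the C11 and C19 ketones under non-basic conditions that should not epimerise C10 or C12 or move the β,γ-unsaturated C19 ketone into conjugation, and that tolerate the free acid and the oxirane.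

**Compound list**
1 | 4,6-dimethyl-2H-pyran-2-one | CC1=CC(C)=CC(=O)O1 | starting material
2 | 3-bromo-4,6-dimethyl-2H-pyran-2-one | CC1=CC(C)=C(Br)C(=O)O1 | intermediate
3 | 4,6-dimethyl-3-(2-oxopropyl)-2H-pyran-2-one | CC(=O)CC1=C(C)C=C(C)OC1=O | intermediate
4 | 3-[(2S)-2-hydroxypropyl]-4,6-dimethyl-2H-pyran-2-one | C[C@H](O)CC1=C(C)C=C(C)OC1=O | intermediate
5 | 3-[(2S)-2-(TBSO)propyl]-4,6-dimethyl-2H-pyran-2-one | C[C@H](O[Si](C)(C)C(C)(C)C)CC1=C(C)C=C(C)OC1=O | intermediate
6 | lithium 3-[(2S)-2-(TBSO)propyl]-4-methyl-6-methylidene-6H-pyran-2-olate | C[C@H](O[Si](C)(C)C(C)(C)C)CC1=C([O-])OC(=C)C=C1C.[Li+] | intermediate (not isolated)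
7 | 3-[(2S)-2-(TBSO)propyl]-4-methyl-6-methylidene-2-(trimethylsilyloxy)-6H-pyran | C[C@H](O[Si](C)(C)C(C)(C)C)CC1=C(O[Si](C)(C)C)OC(=C)C=C1C | intermediate (not isolated)
8 | 6-(bromomethyl)-3-[(2S)-2-(TBSO)propyl]-4-methyl-2H-pyran-2-one | C[C@H](O[Si](C)(C)C(C)(C)C)CC1=C(C)C=C(CBr)OC1=O | intermediate
9 | (4R)-4-benzyl-3-propanoyl-1,3-oxazolidin-2-one | CCC(=O)N1[C@H](Cc2ccccc2)COC1=O | starting material
10 | sodium (Z)-enolate of 9 | C/C=C(\[O-])N1[C@H](Cc2ccccc2)COC1=O.[Na+] | intermediate (not isolated)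
11 | (4R)-4-benzyl-3-[(2S)-2-methyl-3-{4-methyl-6-oxo-5-[(2S)-2-(TBSO)propyl]-6H-pyran-2-yl}propanoyl]-1,3-oxazolidin-2-one | C[C@H](O[Si](C)(C)C(C)(C)C)CC1=C(C)C=C(C[C@H](C)C(=O)N2[C@H](Cc3ccccc3)COC2=O)OC1=O | intermediate
12 | 6-[(2S)-3-hydroxy-2-methylpropyl]-4-methyl-3-[(2S)-2-(TBSO)propyl]-2H-pyran-2-one | C[C@H](O[Si](C)(C)C(C)(C)C)CC1=C(C)C=C(C[C@H](C)CO)OC1=O | intermediate
13 | (2S)-2-methyl-3-{4-methyl-6-oxo-5-[(2S)-2-(TBSO)propyl]-6H-pyran-2-yl}propanal | C[C@H](O[Si](C)(C)C(C)(C)C)CC1=C(C)C=C(C[C@H](C)C=O)OC1=O | intermediate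
14 | diisopinocampheylborinate ester of 15 (O–B(Ipc)2 at C11) | C[C@H](O[Si](C)(C)C(C)(C)C)CC1=C(C)C=C(C[C@H](C)[C@H](OB([C@H]2C[C@H]3C[C@@H]([C@@H]2C)C3(C)C)[C@H]2C[C@H]3C[C@@H]([C@@H]2C)C3(C)C)[C@H](C)C=C)OC1=O | intermediate (not isolated)
15 | 6-[(2S,3S,4R)-3-hydroxy-2,4-dimethylhex-5-en-1-yl]-4-methyl-3-[(2S)-2-(TBSO)propyl]-2H-pyran-2-one | C[C@H](O[Si](C)(C)C(C)(C)C)CC1=C(C)C=C(C[C@H](C)[C@H](O)[C@H](C)C=C)OC1=O | intermediate
16 | (2S,3S,4R)-2,4-dimethyl-1-{4-methyl-6-oxo-5-[(2S)-2-(TBSO)propyl]-6H-pyran-2-yl}hex-5-en-3-yl prop-2-enoate | C[C@H](O[Si](C)(C)C(C)(C)C)CC1=C(C)C=C(C[C@H](C)[C@H](OC(=O)C=C)[C@H](C)C=C)OC1=O | intermediate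
17 | (5R,6S)-5-methyl-6-[(2S)-1-{4-methyl-6-oxo-5-[(2S)-2-(TBSO)propyl]-6H-pyran-2-yl}propan-2-yl]-5,6-dihydro-2H-pyran-2-one | C[C@H](O[Si](C)(C)C(C)(C)C)CC1=C(C)C=C(C[C@H](C)[C@@H]2OC(=O)C=C[C@H]2C)OC1=O | intermediate
18 | bridged [4+2] adduct (2-oxabicyclo[2.2.2]oct-5-en-3-one with bridgeheads C14 and C17; endo/exo at the bridgeheads not defined) | C[C@H](O[Si](C)(C)C(C)(C)C)CC12C(C)=CC3(C[C@H](C)[C@@H]4OC(=O)[C@H]1[C@H]3[C@H]4C)OC2=O | intermediate (not isolated)
19 | tricyclic lactone, rings A and B with C7(=O)–O–C11 bridge, C19 OTBS (8S,9R,10R,11S,12S,19S) | C[C@H](O[Si](C)(C)C(C)(C)C)CC1=C(C)C=C2C[C@H](C)[C@@H]3OC(=O)[C@H]1[C@H]2[C@H]3C | intermediate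
20 | tricyclic lactol (C7 hemiacetal of 19, anomeric mixture) | C[C@H](O[Si](C)(C)C(C)(C)C)CC1=C(C)C=C2C[C@H](C)[C@@H]3OC(O)[C@H]1[C@H]2[C@H]3C | intermediate
21 | ring-opened hydroxy aldehyde (C7 aldehyde on C8, C11 OH) | C[C@H](O[Si](C)(C)C(C)(C)C)CC1=C(C)C=C2C[C@H](C)[C@H](O)[C@H](C)[C@@H]2[C@@H]1C=O | intermediate (not isolated)
22 | ethyl (E)-enoate (C5 ester, C6=C7), C11 OH, C19 OTBS (8S,9S,10R,11S,12S,19S) | C[C@H](O[Si](C)(C)C(C)(C)C)CC1=C(C)C=C2C[C@H](C)[C@H](O)[C@H](C)[C@@H]2[C@@H]1/C=C(\C)C(=O)OCC | intermediate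
23 | C11 triethylsilyl ether of 22 | C[C@H](O[Si](C)(C)C(C)(C)C)CC1=C(C)C=C2C[C@H](C)[C@H](O[Si](CC)(CC)CC)[C@H](C)[C@@H]2[C@@H]1/C=C(\C)C(=O)OCC | intermediate
24 | allylic alcohol (C5 CH2OH) | C[C@H](O[Si](C)(C)C(C)(C)C)CC1=C(C)C=C2C[C@H](C)[C@H](O[Si](CC)(CC)CC)[C@H](C)[C@@H]2[C@@H]1/C=C(\C)CO | intermediate
25 | (E)-enal (C5 aldehyde) | C[C@H](O[Si](C)(C)C(C)(C)C)CC1=C(C)C=C2C[C@H](C)[C@H](O[Si](CC)(CC)CC)[C@H](C)[C@@H]2[C@@H]1/C=C(\C)C=O | intermediate
26 | ethyl (2E,4E)-dienoate (C3 ester) | C[C@H](O[Si](C)(C)C(C)(C)C)CC1=C(C)C=C2C[C@H](C)[C@H](O[Si](CC)(CC)CC)[C@H](C)[C@@H]2[C@@H]1/C=C(\C)/C=C(\C)C(=O)OCC | intermediate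
27 | (2E,4E)-dienol (C3 CH2OH) | C[C@H](O[Si](C)(C)C(C)(C)C)CC1=C(C)C=C2C[C@H](C)[C@H](O[Si](CC)(CC)CC)[C@H](C)[C@@H]2[C@@H]1/C=C(\C)/C=C(\C)CO | intermediate
28 | (4S,5S)-epoxy alcohol | C[C@H](O[Si](C)(C)C(C)(C)C)CC1=C(C)C=C2C[C@H](C)[C@H](O[Si](CC)(CC)CC)[C@H](C)[C@@H]2[C@@H]1/C=C(\C)[C@@H]1O[C@@]1(C)CO | intermediate
29 | (4R,5S)-epoxy aldehyde | C[C@H](O[Si](C)(C)C(C)(C)C)CC1=C(C)C=C2C[C@H](C)[C@H](O[Si](CC)(CC)CC)[C@H](C)[C@@H]2[C@@H]1/C=C(\C)[C@@H]1O[C@@]1(C)C=O | intermediate
30 | methyl (2E)-enoate, (4S,5S)-epoxide, C11 OTES, C19 OTBS | C[C@H](O[Si](C)(C)C(C)(C)C)CC1=C(C)C=C2C[C@H](C)[C@H](O[Si](CC)(CC)CC)[C@H](C)[C@@H]2[C@@H]1/C=C(\C)[C@@H]1O[C@@]1(C)/C=C/C(=O)OC | intermediate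
31 | bis-silylated C1 acid | C[C@H](O[Si](C)(C)C(C)(C)C)CC1=C(C)C=C2C[C@H](C)[C@H](O[Si](CC)(CC)CC)[C@H](C)[C@@H]2[C@@H]1/C=C(\C)[C@@H]1O[C@@]1(C)/C=C/C(=O)O | intermediate
32 | C11,C19-diol acid | C[C@H](O)CC1=C(C)C=C2C[C@H](C)[C@H](O)[C@H](C)[C@@H]2[C@@H]1/C=C(\C)[C@@H]1O[C@@]1(C)/C=C/C(=O)O | intermediate
33 | CNP0214881.1, (2E,6E)-(4S,5S,8S,9S,10R,12S) | CC(=O)CC1=C(C)C=C2C[C@H](C)C(=O)[C@H](C)[C@@H]2[C@@H]1/C=C(\C)[C@@H]1O[C@@]1(C)/C=C/C(=O)O | target

**Totals**
Total step count: 25. Longest linear sequence: 25 steps (1 → 33); 9 is purchased.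

**Steps most likely to fail**

Step 12. The cycloaddition may be too slow: an alkylated pyrone meets an unactivated enoate through a strained bicyclo[3.3.1]-type transition state. Long heating then favours decomposition, 1,5-hydrogen shift of the product diene or its dehydrogenation. The fallback sets out from 17 and raises the diene reactivity with a removable activating group. Bromination of the free pyrone position C15 (NBS, MeCN, rt) should give the bromopyrone F1; bromo-2-pyrones are ambiphilic dienes that cycloadd at lower temperature. Heating F1 (toluene, about 110 °C) should pass through the bridged bromo adduct F2 and, after CO2 loss, give the bromodiene lactone F3. Hydrodebromination of the vinyl bromide (Pd(PPh3)4 cat., Bu3SnH, THF) comes back to the route at 19.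

Step 14. The lactol may open too little to react. The transient aldehyde is α-stereogenic and β,γ-unsaturated, so C8 may epimerise or the diene may shift into conjugation. The freed C11 hydroxyl may also add in conjugate fashion to C7 of the new enoate. The fallback sets out from 19 and avoids both lactol and free hydroxyl. Reduction (LiBH4, THF) should give the diol F4, and double silylation (Et3SiOTf, 2,6-lutidine) the bis(triethylsilyl) ether F5. Swern oxidation ((COCl)2, DMSO, then Et3N, −78 → −30 °C) converts a primary triethylsilyl ether directly into the aldehyde while the hindered secondary silyl ether stays, giving the silylated aldehyde F6. Wittig reaction with Ph3P=C(CH3)CO2Et at 40 °C comes back to the route at 23.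

Step 9. The crotylboration is a mismatched double stereodifferentiation, so facial selectivity may be poor and the Felkin anti isomer may compete. The fallback sets out from 13 and replaces the crotylborane by a chiral allenylzinc reagent (Marshall propargylation). (S)-But-3-yn-2-yl methanesulfonate, Pd(OAc)2 (5 mol%), PPh3 and Et2Zn in THF at −20 °C should give the anti homopropargylic alcohol F7. The stereochemical course is anti SN2' palladation followed by syn SE2' addition, a net inversion at the propargylic carbon. Semihydrogenation (H2, Pd/CaCO3 poisoned with Pb(OAc)2, quinoline) comes back to the route at 15.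

**Further compounds**
F1 | step 12 | C15-bromo analogue of 17 (5-bromopyrone) | C[C@H](O[Si](C)(C)C(C)(C)C)CC1=C(C)C(Br)=C(C[C@H](C)[C@@H]2OC(=O)C=C[C@H]2C)OC1=O
F2 | step 12 | bridged bromo cycloadduct (not isolated; bridgeheads not defined) | C[C@H](O[Si](C)(C)C(C)(C)C)CC12C(C)=C(Br)C3(C[C@H](C)[C@@H]4OC(=O)[C@H]1[C@H]3[C@H]4C)OC2=O
F3 | step 12 | C15-bromo analogue of 19 | C[C@H](O[Si](C)(C)C(C)(C)C)CC1=C(C)C(Br)=C2C[C@H](C)[C@@H]3OC(=O)[C@H]1[C@H]2[C@H]3C
F4 | step 14 | C7,C11-diol from reduction of 19 | C[C@H](O[Si](C)(C)C(C)(C)C)CC1=C(C)C=C2C[C@H](C)[C@H](O)[C@H](C)[C@@H]2[C@@H]1CO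
F5 | step 14 | C7,C11-bis(triethylsilyl) ether of F4 | C[C@H](O[Si](C)(C)C(C)(C)C)CC1=C(C)C=C2C[C@H](C)[C@H](O[Si](CC)(CC)CC)[C@H](C)[C@@H]2[C@@H]1CO[Si](CC)(CC)CC
F6 | step 14 | C7 aldehyde with C11 triethylsilyl ether | C[C@H](O[Si](C)(C)C(C)(C)C)CC1=C(C)C=C2C[C@H](C)[C@H](O[Si](CC)(CC)CC)[C@H](C)[C@@H]2[C@@H]1C=O
F7 | step 9 | homopropargylic alcohol (terminal alkyne analogue of 15) | C[C@H](O[Si](C)(C)C(C)(C)C)CC1=C(C)C=C(C[C@H](C)[C@H](O)[C@H](C)C#C)OC1=O
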